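**Retrosynthetic overview**
- The target is opened at the silyl ether and at the two esters: the C-5 ester comes from an axial allylic alcohol and (E)-3-methylpent-2-enoic acid (late Yamaguchi coupling), the C-5 oxygen from SeO2 allylic oxidation, and the C-3 ester from an α-hydroxy ketone (Davis oxidation) and (R)-2-methylbutanoic acid.
- The trans-hydrindan-2-one is opened by a Dieckmann/decarboxylation disconnection to a 2,3-trans-3,4-trans methylenecyclohexane diester; the five-membered ring is formed second.
- The diester comes from three pieces: (S)-cryptone (six-membered ring formed first, by organocatalytic Michael addition and aldol condensation), the silyl ketene acetal of methyl (R)-3-silyloxybutanoate (brings C-1, C-2 and the hydroxyethyl stereocentre; joined by Mukaiyama–Michael addition), and allyl bromoacetate (C-3).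
- The enone, the ketene acetal and the two acids (each 7–10 non-hydrogen atoms without silyl groups) are made separately and joined in steps 5, 12 and 16.

Assumption: hydrindane (octahydroindene) numbering C1–C7a is used for the bicyclic compounds (C1 bears the hydroxyethyl group, C2 is the ring ketone, C4 carries the methylene; β is the face of H-7a, α the face of H-3a); the carbon that becomes C-1 is formed in the Mukaiyama–Michael step as a mixture of epimers, the intermediates are drawn as the epimer with the final configuration, and both epimers converge in the decarboxylation/equilibration step.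

**Route**

Step 1
Reactants: 1 3-methylbutanal; 2 but-3-en-2-one
Product: 3 (S)-2-isopropyl-5-oxohexanal
Conditions: (S)-2-[diphenyl(trimethylsilyloxy)methyl]pyrrolidine (5 mol %), ethyl 3,4-dihydroxybenzoate (20 mol %), neat, 4 °C
Reagents that add atoms: none
Why: Enamine-catalysed asymmetric Michael addition (Hayashi–Jørgensen-type catalyst) in which the E-enamine of 1 adds to 2 on the face away from the diphenyl(silyloxy)methyl group, setting the isopropyl-bearing stereocentre (S), the future C-7.

Step 2
Reactants: 3 (S)-2-isopropyl-5-oxohexanal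
Product: 4 (S)-4-isopropylcyclohex-2-en-1-one ((S)-cryptone)
Conditions: KOH (0.1 M aq), n-Bu4NOH (cat.), Et2O–THF, reflux
Reagents that add atoms: none
Why: Intramolecular aldol condensation (methyl ketone enolate onto the aldehyde, then E1cB loss of water) closes the six-membered ring faster than the α-stereocentre epimerises, so the (S) centre is kept.

Step 3
Reactants: 5 methyl (R)-3-hydroxybutanoate
Product: 6 methyl (R)-3-[(tert-butyldimethylsilyl)oxy]butanoate
Conditions: TBSCl, imidazole, DMF, rt
Reagents that add atoms: tert-butyldimethylsilyl chloride, CC(C)(C)[Si](C)(C)Cl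
Why: Imidazole-promoted silylation of the secondary alcohol leaves the stereocentre (the future C-1′, R) untouched.

Step 4
Reactants: 6 methyl (R)-3-[(tert-butyldimethylsilyl)oxy]butanoate
Product: 7 (R,E)-3-[(tert-butyldimethylsilyl)oxy]-1-methoxy-1-[(trimethylsilyl)oxy]but-1-ene
Conditions: LiN(iPr)2, THF, −78 °C; Me3SiCl, −78 °C → rt; non-aqueous work-up
Reagents that add atoms: chlorotrimethylsilane, C[Si](C)(C)Cl
Why: Kinetic ester enolisation at −78 °C and O-silylation (Ireland conditions) give the ketene silyl acetal, mainly E, without β-elimination of the silyloxy group; no new stereocentre is formed.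

Step 5
Reactants: 4 (S)-cryptone; 7 the silyl ketene acetal
Product: 8 methyl (2S,3R)-3-[(tert-butyldimethylsilyl)oxy]-2-[(1S,6S)-6-isopropyl-3-[(trimethylsilyl)oxy]cyclohex-2-en-1-yl]butanoate
Conditions: Tf2NH (2 mol %), CH2Cl2, −78 °C; Et3N quench, non-aqueous work-up
Reagents that add atoms: none
Why: Mukaiyama–Michael addition catalysed by the silyl triflimide formed in situ, in which the ketene acetal attacks the enone β-carbon axially and anti to the isopropyl group (setting C-7a trans to it) and the silyl group moves to oxygen to give the regiodefined C3a=C4 enol ether.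

Step 6
Reactants: 9 bromoacetyl bromide; 10 prop-2-en-1-ol
Product: 11 allyl bromoacetate
Conditions: pyridine, CH2Cl2, 0 °C
Reagents that add atoms: none
Why: Nucleophilic acyl substitution at the acid bromide, which reacts far faster than the alkyl bromide, with pyridine as acid scavenger.

Step 7
Reactants: 8 the silyl enol ether; 11 allyl bromoacetate
Product: 12 methyl (2S,3R)-2-[(1S,2R,6S)-2-[2-(allyloxy)-2-oxoethyl]-6-isopropyl-3-oxocyclohexyl]-3-[(tert-butyldimethylsilyl)oxy]butanoate
Conditions: BnMe3NF (anhydrous, 1.1 equiv), 4 Å MS, THF, −40 °C → rt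
Reagents that add atoms: none
Why: Regiospecific enolate alkylation (Kuwajima-type) in which fluoride cleaves only the enol silyl ether to the ammonium enolate at C-3a, which is C-alkylated by the activated α-bromo ester anti to the neighbouring C-7a substituent, setting C-3a trans to it (all-equatorial ketone).

Step 8
Reactants: 12 the keto diester
Product: 13 methyl (2S,3R)-2-[(1S,2R,6S)-2-[2-(allyloxy)-2-oxoethyl]-6-isopropyl-3-methylenecyclohexyl]-3-[(tert-butyldimethylsilyl)oxy]butanoate
Conditions: Ph3PCH3Br (2.0 equiv), KOt-Bu (1.9 equiv), toluene, 0 °C → rt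
Reagents that add atoms: methyltriphenylphosphonium bromide, C[P+](c1ccccc1)(c1ccccc1)c1ccccc1.[Br-]
Why: Wittig methylenation, in which the non-stabilised ylide reacts only with the ketone (esters are inert) and the α-centre C-3a is already in its preferred equatorial configuration, so the base cannot erode it.

Step 9
Reactants: 13 the methylene diester
Product: 15 (1S,3aR,7S,7aS)-1-[(R)-1-[(tert-butyldimethylsilyl)oxy]ethyl]-7-isopropyl-4-methyleneoctahydro-2H-inden-2-one, via allyl β-keto ester 14 (not isolated)
Conditions: LiN(SiMe3)2 (2.2 equiv), THF, −78 → 0 °C; AcOH; then Pd(PPh3)4 (5 mol %), morpholine, rt; then DBU (0.3 equiv), rt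
Reagents that add atoms: none
Why: Dieckmann condensation in which the less hindered CH2 ester enolate (C-3) attacks the methyl ester (C-2) to close the trans-fused five-membered ring, followed by Tsuji-type deallylation with zerovalent palladium (morpholine traps the allyl group), loss of CO2, and DBU equilibration of C-1 to the pseudo-equatorial 1β configuration.

Step 10
Reactants: 15 the hydrindanone
Product: 16 (1S,3S,3aR,7S,7aS)-1-[(R)-1-[(tert-butyldimethylsilyl)oxy]ethyl]-3-hydroxy-7-isopropyl-4-methyleneoctahydro-2H-inden-2-one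
Conditions: KN(SiMe3)2, THF, −78 °C; 2-(phenylsulfonyl)-3-phenyloxaziridine, −78 °C; aq NH4Cl
Reagents that add atoms: 2-(phenylsulfonyl)-3-phenyloxaziridine (Davis reagent), O=S(=O)(c1ccccc1)N1OC1c1ccccc1
Why: Davis α-hydroxylation of the kinetic enolate, in which the base removes a proton from the CH2 (C-3) and not from the hindered methine C-1, and oxygen is expected to be delivered to the β face, anti to the pseudo-axial H-3a (torsional control), giving the 3β-alcohol.

Step 11
Reactants: 17 (E)-2-methylbut-2-enoic acid (tiglic acid)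
Product: 18 (R)-2-methylbutanoic acid
Conditions: H2 (5 atm), Ru(OAc)2[(R)-H8-BINAP] (0.5 mol %), MeOH, rt
Reagents that add atoms: none
Why: Noyori-type asymmetric hydrogenation of an α,β-unsaturated acid, in which the ruthenium-bound carboxylate and the (R)-diphosphine direct H2 to one enantioface and set the (R)-α-stereocentre (about 97% ee expected).

Step 12
Reactants: 16 the 3β-hydroxy ketone; 18 (R)-2-methylbutanoic acid
Product: 19 (1S,3S,3aR,7S,7aS)-1-[(R)-1-[(tert-butyldimethylsilyl)oxy]ethyl]-7-isopropyl-4-methylene-2-oxooctahydro-1H-inden-3-yl (R)-2-methylbutanoate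
Conditions: DCC, DMAP (0.2 equiv), CH2Cl2, 0 °C → rt
Reagents that add atoms: none
Why: Steglich esterification (carbodiimide activation, acyl transfer by DMAP) acylates the only free hydroxyl with retention at C-3 and, at 0 °C, without epimerising the α-centre of the acid.

Step 13
Reactants: 19 the C-3 ester
Product: 20 (1S,3S,3aR,5R,7S,7aS)-1-[(R)-1-[(tert-butyldimethylsilyl)oxy]ethyl]-5-hydroxy-7-isopropyl-4-methylene-2-oxooctahydro-1H-inden-3-yl (R)-2-methylbutanoate
Conditions: SeO2 (0.3 equiv), t-BuOOH (3 equiv), CH2Cl2, 0 °C → rt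
Reagents that add atoms: selenium dioxide, O=[Se]=O (delivers the oxygen); tert-butyl hydroperoxide, CC(C)(C)OO (re-oxidises selenium)
Why: Selenium dioxide allylic oxidation (ene reaction then [2,3]-sigmatropic shift), in which the allylic CH2 (C-5) reacts in preference to the ring-fusion CH (C-3a) and oxygen is delivered axially to give the 5α-alcohol with the exocyclic alkene restored; it is run before the enoate is attached because that group has its own allylic C–H bonds.

Step 14
Reactants: 21 methyl but-2-ynoate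
Product: 22 methyl (E)-3-methylpent-2-enoate
Conditions: Et2CuLi (from EtLi and CuI), THF, −78 °C; MeOH, −78 °C
Reagents that add atoms: ethyllithium, [Li]CC (used as lithium diethylcuprate)
Why: Syn-carbocupration of the ynoate puts ethyl on the β-carbon and copper on the α-carbon on the same side, and protonation at −78 °C with retention gives only the E-alkene (ethyl trans to the ester).

Step 15
Reactants: 22 methyl (E)-3-methylpent-2-enoate
Product: 23 (E)-3-methylpent-2-enoic acid
Conditions: LiOH, THF–H2O, rt; then 1 M HCl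
Reagents that add atoms: lithium hydroxide, [Li+].[OH-]
Why: Ester saponification by acyl–oxygen cleavage followed by acidification, under conditions too mild to isomerise the trisubstituted alkene.

Step 16
Reactants: 20 the 5α-allylic alcohol; 23 (E)-3-methylpent-2-enoic acid
Product: 25 the tert-butyldimethylsilyl ether of the target, (1S,3S,3aR,5R,7S,7aS)-1-[(R)-1-[(tert-butyldimethylsilyl)oxy]ethyl]-7-isopropyl-4-methylene-3-{[(R)-2-methylbutanoyl]oxy}-2-oxooctahydro-1H-inden-5-yl (E)-3-methylpent-2-enoate, via mixed anhydride 24 (not isolated)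
Conditions: 2,4,6-Cl3C6H2COCl, Et3N, THF, rt; then 20, DMAP, toluene, rt
Reagents that add atoms: 2,4,6-trichlorobenzoyl chloride, O=C(Cl)c1c(Cl)cc(Cl)cc1Cl (its atoms stay in 24 only, none in 25)
Why: Yamaguchi esterification, in which DMAP attacks the less hindered enoyl carbonyl of the mixed anhydride and the acylpyridinium acylates the hindered axial allylic alcohol with retention at C-5, with no ketene pathway and so no double-bond migration.

Step 17
Reactants: 25 the silyl ether of the target
Product: 26 CNP0224363.2, (1S,3S,3aR,5R,7S,7aS)-1-[(R)-1-hydroxyethyl]-7-isopropyl-4-methylene-3-{[(R)-2-methylbutanoyl]oxy}-2-oxooctahydro-1H-inden-5-yl (E)-3-methylpent-2-enoate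
Conditions: HF·pyridine, pyridine, THF, 0 °C → rt
Reagents that add atoms: none
Why: Buffered fluoride desilylation frees the secondary alcohol without retro-aldol cleavage or β-elimination of the β-hydroxy ketone and without touching the two esters.

**Compound list**

1 | 3-methylbutanal | CC(C)CC=O | starting material
2 | but-3-en-2-one | CC(=O)C=C | starting material
3 | (S)-2-isopropyl-5-oxohexanal | CC(=O)CC[C@@H](C(C)C)C=O | intermediate
4 | (S)-4-isopropylcyclohex-2-en-1-one | O=C1C=C[C@H](C(C)C)CC1 | intermediate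
5 | methyl (R)-3-hydroxybutanoate | C[C@@H](O)CC(=O)OC | starting material
6 | methyl (R)-3-[(tert-butyldimethylsilyl)oxy]butanoate | C[C@@H](O[Si](C)(C)C(C)(C)C)CC(=O)OC | intermediate
7 | (R,E)-3-[(tert-butyldimethylsilyl)oxy]-1-methoxy-1-[(trimethylsilyl)oxy]but-1-ene | C[C@@H](O[Si](C)(C)C(C)(C)C)/C=C(\OC)O[Si](C)(C)C | intermediate
8 | methyl (2S,3R)-3-[(tert-butyldimethylsilyl)oxy]-2-[(1S,6S)-6-isopropyl-3-[(trimethylsilyl)oxy]cyclohex-2-en-1-yl]butanoate | C[Si](C)(C)OC1=C[C@@H]([C@@H]([C@@H](C)O[Si](C)(C)C(C)(C)C)C(=O)OC)[C@H](C(C)C)CC1 | intermediate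
9 | bromoacetyl bromide | BrCC(Br)=O | starting material
10 | prop-2-en-1-ol | OCC=C | starting material
11 | allyl bromoacetate | BrCC(=O)OCC=C | intermediate
12 | methyl (2S,3R)-2-[(1S,2R,6S)-2-[2-(allyloxy)-2-oxoethyl]-6-isopropyl-3-oxocyclohexyl]-3-[(tert-butyldimethylsilyl)oxy]butanoate | O=C1[C@H](CC(=O)OCC=C)[C@@H]([C@@H]([C@@H](C)O[Si](C)(C)C(C)(C)C)C(=O)OC)[C@H](C(C)C)CC1 | intermediate
13 | methyl (2S,3R)-2-[(1S,2R,6S)-2-[2-(allyloxy)-2-oxoethyl]-6-isopropyl-3-methylenecyclohexyl]-3-[(tert-butyldimethylsilyl)oxy]butanoate | C=C1[C@H](CC(=O)OCC=C)[C@@H]([C@@H]([C@@H](C)O[Si](C)(C)C(C)(C)C)C(=O)OC)[C@H](C(C)C)CC1 | intermediate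
14 | allyl 1β-[(R)-1-(tert-butyldimethylsilyloxy)ethyl]-7β-isopropyl-4-methylene-2-oxo-trans-hydrindane-3α-carboxylate (3aα-H, 7aβ-H; C-3 labile, keto form drawn) | C=C1[C@H]2[C@@H]([C@@H]([C@@H](C)O[Si](C)(C)C(C)(C)C)C(=O)[C@@H]2C(=O)OCC=C)[C@H](C(C)C)CC1 | intermediate
15 | (1S,3aR,7S,7aS)-1-[(R)-1-[(tert-butyldimethylsilyl)oxy]ethyl]-7-isopropyl-4-methyleneoctahydro-2H-inden-2-one | C=C1[C@H]2[C@@H]([C@@H]([C@@H](C)O[Si](C)(C)C(C)(C)C)C(=O)C2)[C@H](C(C)C)CC1 | intermediate
16 | (1S,3S,3aR,7S,7aS)-1-[(R)-1-[(tert-butyldimethylsilyl)oxy]ethyl]-3-hydroxy-7-isopropyl-4-methyleneoctahydro-2H-inden-2-one | C=C1[C@H]2[C@@H]([C@@H]([C@@H](C)O[Si](C)(C)C(C)(C)C)C(=O)[C@H]2O)[C@H](C(C)C)CC1 | intermediate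
17 | (E)-2-methylbut-2-enoic acid | C/C=C(\C)C(=O)O | starting material
18 | (R)-2-methylbutanoic acid | CC[C@@H](C)C(=O)O | intermediate
19 | (1S,3S,3aR,7S,7aS)-1-[(R)-1-[(tert-butyldimethylsilyl)oxy]ethyl]-7-isopropyl-4-methylene-2-oxooctahydro-1H-inden-3-yl (R)-2-methylbutanoate | C=C1[C@H]2[C@@H]([C@@H]([C@@H](C)O[Si](C)(C)C(C)(C)C)C(=O)[C@H]2OC(=O)[C@H](C)CC)[C@H](C(C)C)CC1 | intermediate
20 | (1S,3S,3aR,5R,7S,7aS)-1-[(R)-1-[(tert-butyldimethylsilyl)oxy]ethyl]-5-hydroxy-7-isopropyl-4-methylene-2-oxooctahydro-1H-inden-3-yl (R)-2-methylbutanoate | C=C1[C@H]2[C@@H]([C@@H]([C@@H](C)O[Si](C)(C)C(C)(C)C)C(=O)[C@H]2OC(=O)[C@H](C)CC)[C@H](C(C)C)C[C@H]1O | intermediate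
21 | methyl but-2-ynoate | CC#CC(=O)OC | starting material
22 | methyl (E)-3-methylpent-2-enoate | CC/C(C)=C/C(=O)OC | intermediate
23 | (E)-3-methylpent-2-enoic acid | CC/C(C)=C/C(=O)O | intermediate
24 | (E)-3-methylpent-2-enoic 2,4,6-trichlorobenzoic anhydride | CC/C(C)=C/C(=O)OC(=O)c1c(Cl)cc(Cl)cc1Cl | intermediate
25 | (1S,3S,3aR,5R,7S,7aS)-1-[(R)-1-[(tert-butyldimethylsilyl)oxy]ethyl]-7-isopropyl-4-methylene-3-{[(R)-2-methylbutanoyl]oxy}-2-oxooctahydro-1H-inden-5-yl (E)-3-methylpent-2-enoate | C=C1[C@H]2[C@@H]([C@@H]([C@@H](C)O[Si](C)(C)C(C)(C)C)C(=O)[C@H]2OC(=O)[C@H](C)CC)[C@H](C(C)C)C[C@H]1OC(=O)/C=C(\C)CC | intermediate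
26 | (1S,3S,3aR,5R,7S,7aS)-1-[(R)-1-hydroxyethyl]-7-isopropyl-4-methylene-3-{[(R)-2-methylbutanoyl]oxy}-2-oxooctahydro-1H-inden-5-yl (E)-3-methylpent-2-enoate | C=C1[C@H]2[C@@H]([C@@H]([C@@H](C)O)C(=O)[C@H]2OC(=O)[C@H](C)CC)[C@H](C(C)C)C[C@H]1OC(=O)/C=C(\C)CC | target

**Step count and risks**

Total step count: 17.
Longest linear sequence: 11 steps (steps 1, 2, 5, 7, 8, 9, 10, 12, 13, 16, 17; the branch through steps 3 and 4 is equally long).

Steps most likely to fail, each with a fallback:

Step 7 (fluoride-triggered alkylation). The naked enolate may scramble, O-alkylate or attack an ester, and fluoride may touch the silyl ether. Fallback: the C3a–C3 bond is made by a radical instead of an enolate. Bromide 11 is converted by Finkelstein exchange (NaI, acetone) into allyl iodoacetate F1. F1 is then added to silyl enol ether 8 under Et3B/air initiation (CH2Cl2, −20 °C). The electrophilic alkoxycarbonylmethyl radical attacks C-3a anti to the C-7a substituent, and iodine transfer with loss of Me3SiI gives the ketone. This sets out from 8 (with 11) and comes back to the route at 12.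

Step 10 (facial selectivity of the enolate oxidation). If the oxaziridine attacks from the α face, the product is the 3α-alcohol (1S,3R,3aR,7S,7aS)-1-[(R)-1-[(tert-butyldimethylsilyl)oxy]ethyl]-3-hydroxy-7-isopropyl-4-methyleneoctahydro-2H-inden-2-one F2. It is not discarded: Mitsunobu esterification of F2 with acid 18 (PPh3, DIAD, toluene, 0 °C) displaces the activated α-keto alcohol with inversion and installs the 3β-ester in one operation. This sets out from 15 and comes back at 19, so step 12 is not needed.

Step 13 (regio- and stereochemistry of the SeO2 oxidation). If the equatorial alcohol dominates, the product is the 5β-alcohol (1S,3S,3aR,5S,7S,7aS)-1-[(R)-1-[(tert-butyldimethylsilyl)oxy]ethyl]-5-hydroxy-7-isopropyl-4-methylene-2-oxooctahydro-1H-inden-3-yl (R)-2-methylbutanoate F3. It is esterified with acid 23 under Mitsunobu conditions (PPh3, DIAD, THF, 0 °C). SN2 inversion at C-5 gives the axial ester directly. This sets out from 19 and comes back at 25, bypassing 20 and 24.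

**Further compounds**

F1 | step 7 | allyl iodoacetate | ICC(=O)OCC=C
F2 | step 10 | (1S,3R,3aR,7S,7aS)-1-[(R)-1-[(tert-butyldimethylsilyl)oxy]ethyl]-3-hydroxy-7-isopropyl-4-methyleneoctahydro-2H-inden-2-one (3α-alcohol) | C=C1[C@H]2[C@@H]([C@@H]([C@@H](C)O[Si](C)(C)C(C)(C)C)C(=O)[C@@H]2O)[C@H](C(C)C)CC1
F3 | step 13 | (1S,3S,3aR,5S,7S,7aS)-1-[(R)-1-[(tert-butyldimethylsilyl)oxy]ethyl]-5-hydroxy-7-isopropyl-4-methylene-2-oxooctahydro-1H-inden-3-yl (R)-2-methylbutanoate (5β-alcohol) | C=C1[C@H]2[C@@H]([C@@H]([C@@H](C)O[Si](C)(C)C(C)(C)C)C(=O)[C@H]2OC(=O)[C@H](C)CC)[C@H](C(C)C)C[C@@H]1O
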